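**Plan**
- Retrosynthesis: the γ-lactone is opened at O7–C19. The ten-membered ring (C1–C10) is then cut at C8–C9, the bond between the two carbinol carbons of the cis-8,9-diol; this is possible because C8 is also the ketone carbon of a β-keto ester (C8–C17–C19) that can chelate samarium opposite a C9 aldehyde. Further cuts are C8–C17 (aldol), C4–C5 (B-alkyl Suzuki), C2–C3 (vinyl addition) and C1–C14/C10–C11 (Diels–Alder of ring A).
- Forward: ring A (C1, C10–C14) is formed first by a catalytic asymmetric Diels–Alder reaction, oxidised to the 11-hydroxy enone and masked as its C12 ketal. The C5–C8 unit is joined at C4–C5, the β-keto ester is built on C8, SmI2 closes the ten-membered ring at C8–C9, and the lactone ring closes last.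
- Stereochemistry: C1/C10 from the catalyst and the E dienophile, C2 by CBS reduction, C11 by substrate-controlled enolate hydroxylation, C7 from D-glyceraldehyde, the 5Z alkene from a Z-iodoalkene, C8/C9 in the chelated pinacol closure, C17 by equilibration of the lactone.

Key step: step 20

Remarks
- Numbering and abbreviations: briarane numbering is used for all intermediates (ring A = C1, C10–C14; C2–C9 = the chain that closes to the ten-membered ring; C17, C18 (methyl), C19 = propionate unit); TBS = tert-butyldimethylsilyl, PMB = 4-methoxybenzyl.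
- Assumption: the (R)-configured cationic oxazaborolidine is taken to give the (1S,10S) adduct 6 by the usual formyl C–H···O binding model for α-substituted enals; if the sense is the opposite, the (S)-catalyst is used and nothing else changes.
- Assumption: compounds 1, 3, 4, 14, 22 and all unnumbered reagents are purchased.

**Route**

Step 1
Reactants: 1 ethyl vinyl ketone (pent-1-en-3-one)
Product: 2 (Z)-3-(tert-butyldimethylsilyloxy)penta-1,3-diene
Conditions: TBSOTf, Et3N, Et2O, 0 °C
Reagents that add atoms: tert-butyldimethylsilyl triflate, CC(C)(C)[Si](C)(C)OS(=O)(=O)C(F)(F)F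
Why: Soft enolisation and O-silylation of the ethyl ketone (silyl enol ether formation) should give the 2-silyloxydiene as the favoured Z enol ether, which places the future C11 methyl on the outside of the s-cis diene.

Step 2
Reactants: 3 2-[(4-methoxybenzyl)oxy]acetaldehyde; 4 2-(triphenylphosphoranylidene)propanal
Product: 5 (E)-4-[(4-methoxybenzyl)oxy]-2-methylbut-2-enal
Conditions: toluene, 80 °C
Reagents that add atoms: none
Why: Wittig olefination with the formyl-stabilised ylide is E-selective, and this geometry later becomes the cis relation of the C1 methyl and the C10 side chain.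

Step 3
Reactants: 2 (Z)-3-(tert-butyldimethylsilyloxy)penta-1,3-diene; 5 (E)-4-[(4-methoxybenzyl)oxy]-2-methylbut-2-enal
Product: 6 (1S,10S)-ring A aldehyde (C1 methyl and formyl C2; C10 CH2OPMB; C12 TBS enol ether C12=C13; C11 methyl epimers)
Conditions: (R)-3,3-diphenyl-1-(2-methylphenyl)tetrahydro-1H,3H-pyrrolo[1,2-c][1,3,2]oxazaborole·HNTf2 (20 mol%), CH2Cl2, −78 → −40 °C; Et3N quench
Reagents that add atoms: none
Why: Cationic-oxazaborolidine-catalysed Diels–Alder reaction in which the silyloxy-activated diene terminus C11 bonds to the enal β-carbon C10 and C14 to C1, the E geometry of 5 is carried suprafacially into the cis relation of the C1 methyl and the C10 CH2OPMB group, and the catalyst, which binds the s-trans enal and shields one face, sets the absolute configuration of C1 and C10; C11 is left as a mixture because it is enolised in step 9.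

Step 4
Reactants: 6 (1S,10S)-ring A aldehyde
Product: 7 (1S,10S)-vinyl carbinols (C2 epimers)
Conditions: CH2=CHMgBr, THF, −78 °C; H2O
Reagents that add atoms: vinylmagnesium bromide, C=C[Mg]Br
Why: Grignard 1,2-addition to the neopentyl aldehyde; the C2 configuration is not controlled here because the carbinol is oxidised in step 5.

Step 5
Reactants: 7 (1S,10S)-vinyl carbinols
Product: 8 (1S,10S)-vinyl ketone (C2 ketone)
Conditions: Dess–Martin periodinane, pyridine, CH2Cl2, 0 °C
Reagents that add atoms: none
Why: Dess–Martin oxidation of the allylic alcohol under buffered, non-aqueous conditions should leave the silyl enol ether and the PMB ether untouched.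

Step 6
Reactants: 8 (1S,10S)-vinyl ketone
Product: 9 (1S,2R,10S)-vinyl carbinol
Conditions: (S)-1-methyl-3,3-diphenyltetrahydro-1H,3H-pyrrolo[1,2-c][1,3,2]oxazaborole (20 mol%), catecholborane, toluene, −78 °C
Reagents that add atoms: none
Why: Corey–Bakshi–Shibata reduction under reagent control: the quaternary C1 acts as the large and the vinyl group as the small ketone substituent, so the (S)-oxazaborolidine should deliver hydride to the face that gives the (2R)-carbinol.

Step 7
Reactants: 9 (1S,2R,10S)-vinyl carbinol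
Product: 10 (1S,2R,10S)-C2 TBS ether
Conditions: TBSOTf, 2,6-lutidine, CH2Cl2, −78 → 0 °C
Reagents that add atoms: tert-butyldimethylsilyl triflate, CC(C)(C)[Si](C)(C)OS(=O)(=O)C(F)(F)F
Why: Silylation with the silyl triflate is the standard way to protect a hindered secondary alcohol and does not affect the existing stereocentres.

Step 8
Reactants: 10 (1S,2R,10S)-C2 TBS ether
Product: 11 (1S,2R,10S)-ring A enone (C12 ketone, C13=C14; C11 epimers)
Conditions: Pd(OAc)2 (1.1 equiv), MeCN, rt
Reagents that add atoms: none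
Why: Saegusa–Ito oxidation: the silyl enol ether is transmetallated to a palladium enolate and β-hydride elimination, possible only toward C14, gives the C13=C14 enone conjugated with C12.

Step 9
Reactants: 11 (1S,2R,10S)-ring A enone
Product: 12 (1S,2R,10S,11S)-11-hydroxy enone
Conditions: KN(SiMe3)2, THF, −78 °C; (±)-trans-2-(phenylsulfonyl)-3-phenyloxaziridine, −78 °C; AcOH quench
Reagents that add atoms: 2-(phenylsulfonyl)-3-phenyloxaziridine, O=S(=O)(c1ccccc1)N1OC1c1ccccc1
Why: Davis oxidation of the cross-conjugated potassium enolate (C11 is the only enolisable position because C1 is quaternary); the oxaziridine should approach C11 from the face opposite the adjacent C10 CH2OPMB group and the C1 methyl, so that the new hydroxyl is trans to C9 (11S).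

Step 10
Reactants: 12 (1S,2R,10S,11S)-11-hydroxy enone
Product: 13 (1S,2R,10S,11S)-hydroxy ketal (C12 1,3-dioxolane)
Conditions: ethylene glycol, pyridinium p-toluenesulfonate, benzene, reflux (Dean–Stark)
Reagents that add atoms: ethylene glycol, OCCO
Why: Acid-catalysed ketalisation with azeotropic removal of water; the double bond cannot move out of conjugation toward the quaternary C1, and the silyl and PMB ethers should tolerate the weak acid.

Step 11
Reactants: 14 (R)-2,2-dimethyl-1,3-dioxolane-4-carbaldehyde (D-glyceraldehyde acetonide)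
Product: 15 (4S)-4-[(1Z)-2-iodoprop-1-en-1-yl]-2,2-dimethyl-1,3-dioxolane
Conditions: EtPPh3I, n-BuLi, THF, rt; I2, −78 °C; NaN(SiMe3)2, −20 °C; then 14, −78 °C
Reagents that add atoms: ethyltriphenylphosphonium iodide, CC[P+](c1ccccc1)(c1ccccc1)c1ccccc1.[I-]; iodine, II
Why: Wittig olefination with the α-iodo ylide (Stork–Zhao-type) gives the Z-2-iodoalkene in which iodine is cis to C7; C7 is taken unchanged from D-glyceraldehyde.

Step 12
Reactants: 15 (4S)-4-[(1Z)-2-iodoprop-1-en-1-yl]-2,2-dimethyl-1,3-dioxolane
Product: 16 (2S,3Z)-4-iodopent-3-ene-1,2-diol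
Conditions: AcOH/H2O (4:1), 40 °C
Reagents that add atoms: none
Why: Acid hydrolysis of the terminal acetonide is routine and touches neither the vinyl iodide nor C7.

Step 13
Reactants: 16 (2S,3Z)-4-iodopent-3-ene-1,2-diol
Product: 17 (2S,3Z)-1,2-bis(tert-butyldimethylsilyloxy)-4-iodopent-3-ene
Conditions: TBSCl, imidazole, DMF, rt
Reagents that add atoms: tert-butyldimethylsilyl chloride, CC(C)(C)[Si](C)(C)Cl
Why: Standard imidazole-promoted silylation of both hydroxyls, so that no free alcohol is present next to a silyl ether under the basic coupling conditions of step 14.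

Step 14
Reactants: 13 (1S,2R,10S,11S)-hydroxy ketal; 17 (2S,3Z)-1,2-bis(tert-butyldimethylsilyloxy)-4-iodopent-3-ene
Product: 19 (1S,2R,5Z,7S,10S,11S)-coupled C1–C8 chain (C2/C7/C8 TBS ethers; C9 PMB ether), via B-alkyl borane 18 (not isolated)
Conditions: 13, 9-borabicyclo[3.3.1]nonane (2.5 equiv), THF, rt; then 17, PdCl2[(Ph2PC5H4)2Fe] (5 mol%), AsPh3, Cs2CO3, DMF/H2O, rt
Reagents that add atoms: none
Why: B-alkyl Suzuki–Miyaura coupling: the borane adds anti-Markovnikov to the terminal vinyl group only (the ring alkene is too hindered), and the palladium-catalysed coupling with the vinyl iodide proceeds with retention, giving the 5Z trisubstituted alkene.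

Step 15
Reactants: 19 (1S,2R,5Z,7S,10S,11S)-coupled C1–C8 chain
Product: 20 (1S,2R,5Z,7S,10S,11S)-C8 primary alcohol
Conditions: HF·pyridine, pyridine, THF, 0 °C
Reagents that add atoms: none
Why: Buffered fluoride desilylation is much faster at the primary silyl ether than at the two secondary ones (selective deprotection).

Step 16
Reactants: 20 (1S,2R,5Z,7S,10S,11S)-C8 primary alcohol
Product: 21 (1S,2R,5Z,7S,10S,11S)-C8 aldehyde
Conditions: Dess–Martin periodinane, pyridine, CH2Cl2, 0 °C; used at once
Reagents that add atoms: none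
Why: Dess–Martin oxidation is non-basic, which should preserve the C7 centre of the α-silyloxy β,γ-unsaturated aldehyde; the tertiary 11-hydroxyl is inert.

Step 17
Reactants: 21 (1S,2R,5Z,7S,10S,11S)-C8 aldehyde; 22 methyl propionate
Product: 24 β-hydroxy ester (C8/C17 epimers), via methyl propionate lithium enolate 23 (not isolated)
Conditions: 22 (2.5 equiv), LiN(iPr)2, THF, −78 °C; then 21, −78 °C; AcOH quench at −78 °C
Reagents that add atoms: none
Why: Lithium ester enolate aldol addition, faster at −78 °C than enolisation of the aldehyde; the new C8 and C17 centres are not controlled because C8 is oxidised in step 19 and C17 is equilibrated in step 24.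

Step 18
Reactants: 24 β-hydroxy ester
Product: 25 C9 primary alcohol (C8/C17 epimers)
Conditions: DDQ, CH2Cl2/pH 7 phosphate buffer (10:1), 0 °C
Reagents that add atoms: none
Why: Oxidative cleavage of the PMB ether (hydride abstraction, then hydrolysis of the oxocarbenium ion); water is kept in excess so that the ion is hydrolysed and not captured by the 11-hydroxyl.

Step 19
Reactants: 25 C9 primary alcohol
Product: 26 (1S,2R,5Z,7S,10R,11S)-keto aldehyde (C9 aldehyde; C8 ketone of the methyl β-keto ester; C17 epimers)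
Conditions: Dess–Martin periodinane (3 equiv), pyridine, CH2Cl2, rt
Reagents that add atoms: none
Why: Dess–Martin oxidation of the primary C9 and secondary C8 hydroxyls (the tertiary 11-hydroxyl is inert) gives the keto aldehyde; C17 becomes a labile β-keto ester centre, so 26 is an interconverting pair of C17 epimers.

Step 20
Reactants: 26 (1S,2R,5Z,7S,10R,11S)-keto aldehyde
Product: 27 (1S,2R,5Z,7S,8R,9R,10S,11S)-ten-membered cis-8,9-diol with open C19 methyl ester (C17 epimers)
Conditions: SmI2 (2.5 equiv), t-BuOH (2 equiv), THF, slow addition of 26 (final 0.002 M), −78 °C; H2O quench at −78 °C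
Reagents that add atoms: none
Why: Divalent samarium transfers one electron to the C9 aldehyde, which is reduced more easily than the ketone; the ketyl carbon adds to the C8 carbonyl, which is held between the ketone and ester oxygens on trivalent samarium, and a second electron gives the samarium diolate that is protonated on quenching. The closest known reaction is the SmI2-promoted keto-aldehyde pinacol cyclisation of β-keto esters to cis-diols, together with SmI2 pinacol macrocyclisations. The ten-membered ring (C1–C10) closes by 10-exo-trig addition of the ketyl carbon to the C=O group, helped by the Z-C5=C6 alkene and the vicinal C1/C10 attachment to ring A, which hold the two carbonyl carbons near each other. The cis relation of the C8 and C9 oxygens should follow from both being bound to one samarium in the closing transition state; the C8 face is expected to be set by attack anti to the C7 silyloxy group of the chelate (polar Felkin–Anh), and the C9 face by the aldehyde rotamer that turns the samarium-bound oxygen away from the C1 and C11 substituents flanking C10. The step needs reduction of the aldehyde alone and ring closure ahead of dimerisation, over-reduction or reductive loss of the α-silyloxy group; the ketal masking of the ring A enone, the chelating ester, high dilution and −78 °C are there to secure this. C17 is not set in this step.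

Step 21
Reactants: 27 ten-membered cis-8,9-diol
Product: 28 C9 acetate (8-hydroxyl free; C17 epimers)
Conditions: Ac2O, DMAP, pyridine, CH2Cl2, rt
Reagents that add atoms: acetic anhydride, CC(=O)OC(C)=O
Why: DMAP-catalysed acetylation distinguishes the secondary 9-hydroxyl from the tertiary 8- and 11-hydroxyls, and blocking O9 leaves O7 as the only oxygen that can later form a γ-lactone with C19.

Step 22
Reactants: 28 C9 acetate
Product: 30 (1S,2R,5Z,7S,8S,9R,10S,11S)-hydroxy lactone (O7–C19 lactone; 2-hydroxyl free; C17 epimers), via desilylated triol ester 29 (not isolated)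
Conditions: HF·pyridine, THF, 0 °C → rt
Reagents that add atoms: none
Why: Acidic fluoride cleaves both silyl ethers and the liberated 7-hydroxyl closes the five-membered lactone on the C19 ester (5-exo-trig acyl substitution with loss of methanol); no stereocentre is touched.

Step 23
Reactants: 30 hydroxy lactone
Product: 31 2,9-diacetate ketal (C17 epimers)
Conditions: Ac2O, DMAP, Et3N, CH2Cl2, rt
Reagents that add atoms: acetic anhydride, CC(=O)OC(C)=O
Why: Acetylation of the only remaining secondary hydroxyl (C2); the tertiary 8- and 11-hydroxyls should not react under these conditions.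

Step 24
Reactants: 31 2,9-diacetate ketal (C17 epimers)
Product: 32 (17R)-2,9-diacetate ketal
Conditions: DBU, toluene, 60 °C
Reagents that add atoms: none
Why: Base-mediated epimerisation through the lactone enolate (thermodynamic control): the C17 methyl should settle trans to the bulky C9 ring bond and cis to the 8-hydroxyl, which is the 17R configuration of the target.

Step 25
Reactants: 32 (17R)-2,9-diacetate ketal
Product: 33 CNP0255369.2 (target)
Conditions: TsOH·H2O (cat.), THF/H2O (4:1), 40 °C
Reagents that add atoms: water, O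
Why: Acid-catalysed hydrolysis of the allylic dioxolane releases the C12 enone; the acetates, the lactone and the tertiary alcohols should tolerate the mild aqueous acid.

**Compound list**

1 | pent-1-en-3-one (ethyl vinyl ketone) | CCC(=O)C=C | starting material
2 | (Z)-3-(tert-butyldimethylsilyloxy)penta-1,3-diene | C/C=C(\O[Si](C)(C)C(C)(C)C)C=C | intermediate
3 | 2-[(4-methoxybenzyl)oxy]acetaldehyde | COc1ccc(COCC=O)cc1 | starting material
4 | 2-(triphenylphosphoranylidene)propanal | CC(C=O)=P(c1ccccc1)(c1ccccc1)c1ccccc1 | starting material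
5 | (E)-4-[(4-methoxybenzyl)oxy]-2-methylbut-2-enal | O=C/C(C)=C/COCc1ccc(OC)cc1 | intermediate
6 | (1S,10S)-ring A aldehyde: cyclohexene C1/C10–C14 with 1-methyl, 1-formyl (C2), 10-CH2OPMB (C9), 11-methyl (both epimers), 12-OTBS enol ether (C12=C13) | COc1ccc(COC[C@@H]2[C@](C)(CC=C(O[Si](C)(C)C(C)(C)C)C2C)C=O)cc1 | intermediate
7 | (1S,10S)-vinyl carbinols: 6 with C2 as CH(OH)CH=CH2 (C2 epimers) | COc1ccc(COC[C@@H]2[C@](C)(CC=C(O[Si](C)(C)C(C)(C)C)C2C)C(O)C=C)cc1 | intermediate
8 | (1S,10S)-vinyl ketone: 6 with C2 as C(=O)CH=CH2 | COc1ccc(COC[C@@H]2[C@](C)(CC=C(O[Si](C)(C)C(C)(C)C)C2C)C(=O)C=C)cc1 | intermediate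
9 | (1S,2R,10S)-vinyl carbinol | COc1ccc(COC[C@@H]2[C@](C)(CC=C(O[Si](C)(C)C(C)(C)C)C2C)[C@H](O)C=C)cc1 | intermediate
10 | (1S,2R,10S)-C2 TBS ether of 9 | COc1ccc(COC[C@@H]2[C@](C)(CC=C(O[Si](C)(C)C(C)(C)C)C2C)[C@H](O[Si](C)(C)C(C)(C)C)C=C)cc1 | intermediate
11 | (1S,2R,10S)-ring A enone: C12 ketone, C13=C14, 11-methyl (both epimers), 1-[CH(OTBS)CH=CH2], 10-CH2OPMB | COc1ccc(COC[C@@H]2[C@](C)(C=CC(=O)C2C)[C@H](O[Si](C)(C)C(C)(C)C)C=C)cc1 | intermediate
12 | (1S,2R,10S,11S)-11-hydroxy enone (11-OH trans to C9) | COc1ccc(COC[C@@H]2[C@](C)(C=CC(=O)[C@@]2(C)O)[C@H](O[Si](C)(C)C(C)(C)C)C=C)cc1 | intermediate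
13 | (1S,2R,10S,11S)-hydroxy ketal: 12 with C12 as 1,3-dioxolane | COc1ccc(COC[C@@H]2[C@](C)(C=CC3(OCCO3)[C@@]2(C)O)[C@H](O[Si](C)(C)C(C)(C)C)C=C)cc1 | intermediate
14 | (R)-2,2-dimethyl-1,3-dioxolane-4-carbaldehyde | O=C[C@H]1COC(C)(C)O1 | starting material
15 | (4S)-4-[(1Z)-2-iodoprop-1-en-1-yl]-2,2-dimethyl-1,3-dioxolane | C/C(I)=C/[C@H]1COC(C)(C)O1 | intermediate
16 | (2S,3Z)-4-iodopent-3-ene-1,2-diol | C/C(I)=C/[C@H](O)CO | intermediate
17 | (2S,3Z)-1,2-bis(tert-butyldimethylsilyloxy)-4-iodopent-3-ene | C/C(I)=C/[C@H](O[Si](C)(C)C(C)(C)C)CO[Si](C)(C)C(C)(C)C | intermediate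
18 | (1S,2R,10S,11S)-B-alkyl borane: 13 with the vinyl group converted to CH2CH2–B(9-borabicyclononyl) at C4 | COc1ccc(COC[C@@H]2[C@](C)(C=CC3(OCCO3)[C@@]2(C)O)[C@H](O[Si](C)(C)C(C)(C)C)CCB2C3CCCC2CCC3)cc1 | intermediate
19 | (1S,2R,5Z,7S,10S,11S)-coupled chain: ring A ketal with C2–OTBS, C5(Me)=C6, C7–OTBS, C8–OTBS, C9–OPMB, 11-OH | COc1ccc(COC[C@@H]2[C@](C)(C=CC3(OCCO3)[C@@]2(C)O)[C@H](O[Si](C)(C)C(C)(C)C)CC/C(C)=C\[C@H](O[Si](C)(C)C(C)(C)C)CO[Si](C)(C)C(C)(C)C)cc1 | intermediate
20 | (1S,2R,5Z,7S,10S,11S)-C8 primary alcohol | COc1ccc(COC[C@@H]2[C@](C)(C=CC3(OCCO3)[C@@]2(C)O)[C@H](O[Si](C)(C)C(C)(C)C)CC/C(C)=C\[C@H](O[Si](C)(C)C(C)(C)C)CO)cc1 | intermediate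
21 | (1S,2R,5Z,7S,10S,11S)-C8 aldehyde | COc1ccc(COC[C@@H]2[C@](C)(C=CC3(OCCO3)[C@@]2(C)O)[C@H](O[Si](C)(C)C(C)(C)C)CC/C(C)=C\[C@H](O[Si](C)(C)C(C)(C)C)C=O)cc1 | intermediate
22 | methyl propionate | CCC(=O)OC | starting material
23 | lithium enolate of methyl propionate | CC=C(OC)O[Li] | intermediate
24 | (1S,2R,5Z,7S,10S,11S)-β-hydroxy ester: C8 carbinol, C17 methyl, C19 methyl ester (C8 and C17 epimers) | COc1ccc(COC[C@@H]2[C@](C)(C=CC3(OCCO3)[C@@]2(C)O)[C@H](O[Si](C)(C)C(C)(C)C)CC/C(C)=C\[C@H](O[Si](C)(C)C(C)(C)C)C(O)C(C)C(=O)OC)cc1 | intermediate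
25 | (1S,2R,5Z,7S,10S,11S)-C9 primary alcohol of 24 (C8 and C17 epimers) | OC[C@@H]1[C@](C)(C=CC2(OCCO2)[C@@]1(C)O)[C@H](O[Si](C)(C)C(C)(C)C)CC/C(C)=C\[C@H](O[Si](C)(C)C(C)(C)C)C(O)C(C)C(=O)OC | intermediate
26 | (1S,2R,5Z,7S,10R,11S)-keto aldehyde: C9 aldehyde on ring A, C2–OTBS, C7–OTBS, C8 ketone, C17 methyl (labile, both epimers), C19 methyl ester; 10R only by priority change | O=C[C@@H]1[C@](C)(C=CC2(OCCO2)[C@@]1(C)O)[C@H](O[Si](C)(C)C(C)(C)C)CC/C(C)=C\[C@H](O[Si](C)(C)C(C)(C)C)C(=O)C(C)C(=O)OC | intermediate
27 | (1S,2R,5Z,7S,8R,9R,10S,11S)-ten-membered cis-8,9-diol, open C19 methyl ester, C2/C7 TBS ethers, C12 ketal (C17 epimers; 8R by rule while O7 is silylated, same spatial arrangement as 8S in 33) | O[C@@H]1[C@@H]2[C@](C)(C=CC3(OCCO3)[C@@]2(C)O)[C@H](O[Si](C)(C)C(C)(C)C)CC/C(C)=C\[C@H](O[Si](C)(C)C(C)(C)C)[C@@]1(O)C(C)C(=O)OC | intermediate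
28 | C9 acetate of 27 (C17 epimers) | CC(=O)O[C@@H]1[C@@H]2[C@](C)(C=CC3(OCCO3)[C@@]2(C)O)[C@H](O[Si](C)(C)C(C)(C)C)CC/C(C)=C\[C@H](O[Si](C)(C)C(C)(C)C)[C@@]1(O)C(C)C(=O)OC | intermediate
29 | desilylated 2,7,8,11-tetrol ester of 28 (C17 epimers) | CC(=O)O[C@@H]1[C@@H]2[C@](C)(C=CC3(OCCO3)[C@@]2(C)O)[C@H](O)CC/C(C)=C\[C@H](O)[C@@]1(O)C(C)C(=O)OC | intermediate
30 | (1S,2R,5Z,7S,8S,9R,10S,11S)-hydroxy lactone: O7–C19 γ-lactone, 9-OAc, 2-OH, 8-OH, 11-OH, C12 ketal (C17 epimers) | CC(=O)O[C@@H]1[C@@H]2[C@](C)(C=CC3(OCCO3)[C@@]2(C)O)[C@H](O)CC/C(C)=C\[C@@H]2OC(=O)C(C)[C@]21O | intermediate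
31 | 2,9-diacetate ketal (C17 epimers) | CC(=O)O[C@@H]1[C@@H]2[C@](C)(C=CC3(OCCO3)[C@@]2(C)O)[C@H](OC(C)=O)CC/C(C)=C\[C@@H]2OC(=O)C(C)[C@]21O | intermediate
32 | (1S,2R,5Z,7S,8S,9R,10S,11S,17R)-2,9-diacetate ketal | CC(=O)O[C@@H]1[C@@H]2[C@](C)(C=CC3(OCCO3)[C@@]2(C)O)[C@H](OC(C)=O)CC/C(C)=C\[C@@H]2OC(=O)[C@H](C)[C@]21O | intermediate
33 | CNP0255369.2: (1S,2R,5Z,7S,8S,9R,10S,11S,17R)-2,9-diacetoxy-8,11-dihydroxy-12-oxobriara-5,13-dien-19,7-olide | CC(=O)O[C@@H]1[C@@H]2[C@](C)(C=CC(=O)[C@@]2(C)O)[C@H](OC(C)=O)CC/C(C)=C\[C@@H]2OC(=O)[C@H](C)[C@]21O | target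

**Step count and risks**

Total: 25 steps. Longest linear sequence: 21 steps (steps 1, 3–10 and 14–25).

The three steps most likely to fail:

1. Step 20 (pinacol closure). The C9 ketyl may be reduced on to the alcohol, dimerise, or trigger loss of the C7 silyloxy group before it reaches the ketone across the forming medium ring, and the closure may show poor facial selectivity. Fallback: setting out from keto aldehyde 26, the two carbonyls are coupled on low-valent titanium (TiCl3·1.5DME, Zn–Cu couple, DME, slow addition, rt, aqueous K2CO3 work-up at the diol stage; McMurry-type pinacol coupling). Here both carbonyl groups are reduced and joined on the metal surface, so the closure no longer depends on a single ketyl adding in solution. The diol comes back to the route at 27 and no new compound is made (F0).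

2. Step 3 (Diels–Alder reaction). The cycloaddition of the trisubstituted enal may be sluggish, the silyl enol ether may add to the activated formyl group (Mukaiyama aldol), or the enantioselectivity may be insufficient. Fallback: setting out from diene 2, the same catalyst is used with the doubly activated, purchasable ethyl (E)-3-methyl-4-oxobut-2-enoate, whose formyl group again directs C11 to the β-carbon, to give the ester aldehyde F1. CH2=CHMgBr at −78 °C adds to the formyl group only and gives the hydroxy ester F2. LiAlH4 reduces the ester to the diol F3. NaH, PMBCl and Bu4NI then etherify the primary C9 hydroxyl in preference to the hindered secondary one, which comes back to the route at 7.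

3. Step 10 (ketalisation). Ketalisation of the hindered, conjugated, α-hydroxylated C12 carbonyl may stay incomplete, or the long acidic reflux may strip the silyl ether. Fallback: setting out from hydroxy enone 12, Me3SiOTf/Et3N caps the tertiary hydroxyl as the trimethylsilyl ether F4. Me3SiOCH2CH2OSiMe3 with catalytic Me3SiOTf at −78 to −20 °C then transfers the dioxolane under water-free, kinetically driven conditions (Noyori ketalisation) to give the silylated ketal F5. K2CO3 in MeOH removes the trimethylsilyl group and comes back to the route at 13.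

**Further compounds**

F0 | step 20 | none | none
F1 | step 3 | ethyl (1S,2S)-5-(tert-butyldimethylsilyloxy)-2-formyl-2,6-dimethylcyclohex-4-ene-1-carboxylate (C6 epimers; ring A aldehyde with C9 as CO2Et) | CCOC(=O)[C@@H]1[C@](C)(CC=C(O[Si](C)(C)C(C)(C)C)C1C)C=O
F2 | step 3 | ethyl (1S,2S)-5-(tert-butyldimethylsilyloxy)-2-(1-hydroxyprop-2-en-1-yl)-2,6-dimethylcyclohex-4-ene-1-carboxylate (carbinol and C6 epimers) | CCOC(=O)[C@@H]1[C@](C)(CC=C(O[Si](C)(C)C(C)(C)C)C1C)C(O)C=C
F3 | step 3 | 1-[(1S,6S)-4-(tert-butyldimethylsilyloxy)-6-(hydroxymethyl)-1,5-dimethylcyclohex-3-en-1-yl]prop-2-en-1-ol (carbinol and C5 epimers) | OC[C@@H]1[C@](C)(CC=C(O[Si](C)(C)C(C)(C)C)C1C)C(O)C=C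
F4 | step 10 | 11-O-trimethylsilyl ether of hydroxy enone 12 | COc1ccc(COC[C@@H]2[C@](C)(C=CC(=O)[C@@]2(C)O[Si](C)(C)C)[C@H](O[Si](C)(C)C(C)(C)C)C=C)cc1
F5 | step 10 | 11-O-trimethylsilyl ether of hydroxy ketal 13 | COc1ccc(COC[C@@H]2[C@](C)(C=CC3(OCCO3)[C@@]2(C)O[Si](C)(C)C)[C@H](O[Si](C)(C)C(C)(C)C)C=C)cc1
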